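Turn both earlier runs into one clock for the flask, which has their equivalents and a larger charge.

| flask | starting complex | incoming ligand | remark | time |
|---|---|---|---|---|
| beta | 0.0050 M | 2 equiv | run made earlier |  |
| alpha | 0.0075 M | 2 equiv | run made earlier |  |
| flask | 0.010 M | 2.00 equiv |  | 6.0 min |

| run | time / min | starting complex / % | complex with one exchanged / % |
|---|---|---|---|
| beta | 0.500 | 82.0 | 16.3 |
| beta | 0.833 | 74.5 | 25.5 |
| beta | 1.33 | 62.0 | 34.0 |
| beta | 2.00 | 49.9 | 47.4 |
| beta | 3.00 | 38.3 | 57.0 |
| beta | 5.00 | 24.8 | 68.2 |
| beta | 8.00 | 12.1 | 72.9 |
| alpha | 0.500 | 77.8 | 23.4 |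
| alpha | 0.833 | 64.4 | 34.7 |
| alpha | 1.33 | 52.1 | 47.5 |
| alpha | 2.00 | 40.4 | 56.7 |
| alpha | 3.00 | 27.5 | 66.4 |
| alpha | 5.00 | 14.4 | 73.3 |
| alpha | 8.00 | 5.1 | 76.1 |

(scatter of a reading: 1 percentage point)

- the numbers in the tables scatter by 1 percentage point (one standard deviation)
- the earlier runs do not show how much of incoming ligand is bound; that part of a forecast is a guess

* part of the starting complex that has reacted at 6.0 min
* share of the unused incoming ligand that is free and not bound as idle adduct, at 6.0 min

The beta run holds about half of its starting complex at 2.00 min, and the alpha run about half at 1.33 min. Unlike a first-order time constant, this time is shorter at the larger charge, while charge times time reads the same in both runs: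

0.600 M·s and 0.599 M·s

So we define the flask's half-time as the beta run's half-time times the beta charge over the flask's charge:

1.00 min

The other time is the asked 6.0 min, and their ratio is:

6.00

The last alpha reading stands at the same ratio, 6.02, with 5.1% of the starting complex left. Our own reckoning for c is therefore 94.9%, within the scatter. For the free share we have no reckoning, since the readings do not show bound ligand.

The forecast gives 94% and 82%; of the part missing from the two columns it says “I assume this is the idle adduct”, and it calls that assignment a guess.

The flask gives 93.8% and 99.8%.

    leaving ligand + incoming ligand ⇌ idle adduct, settled at all times (K = 35.3 L mol⁻¹)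
    starting complex + incoming ligand → leaving ligand + complex with one exchanged (k = 0.654 L mol⁻¹ s⁻¹)
    leaving ligand → by-product carried off (k = 0.157 s⁻¹)
    complex with one exchanged + incoming ligand → leaving ligand + complex with two exchanged (k = 0.0796 L mol⁻¹ s⁻¹)

At 6.00 min the flask holds 19.7% of the starting complex charged as complex with two exchanged, and idle adduct stands at 1.73 × 10⁻⁵ M. A neighbouring flask with 0.017 M of starting complex, at the same equivalents and time, has a half-time of 0.588 min by the same scaling, so its ratio is 10.2. In that flask 98.2% has reacted, and 1.77% of the starting complex is left.

The numbers in the tables are simulated with constants of no real substance, noise included.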